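**Retrosynthetic overview**
1. In benzofuran numbering (O1, C2 aryl, C3 methyl, C3a allyl, C4=C5(OMe), C6=O, C7=C7a), the C4=C5 double bond is put in last, by dehydrogenation of the 4,5-dihydro vinylogous ester (silyl enol ether, then Pd(OAc)2).
2. Feature on which the plan rests: the carbocycle C3a–C4–C5–C6–C7–C7a is a cyclohexane-1,3-dione held as its enol ether. It is fused through C7a (oxidation level of a lactone carbonyl) and C3a (its α-carbon) to the ring O1–C2–C3–C3a–C7a, which is therefore a masked 4-methyl-5-aryl butyrolactone.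
3. Key disconnection: C3a–C4 (Michael) and C7–C7a (Claisen) lead back to the α-allyl lactone and 3-methoxybut-3-en-2-one; acid recloses O1–C7a.
4. The lactone comes from α-allylation of the trans-4-methyl-5-aryl lactone, made from the anti crotylation product of 3,4,5-trimethoxybenzaldehyde by hydroboration–oxidation and oxidative lactonisation.
5. Ring order: the five-membered oxygen ring first (as the lactone), then the six-membered carbocycle; the oxygen ring opens and recloses in the key flask.

Key step: step 6

Assumption: the (S)-configured TRIP phosphoric acid is taken to deliver the crotyl group to the Si face of the aldehyde (1S,2S alcohol); if the sense proves opposite, the (R)-acid is used instead.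

**Route**

Step 1
Reactants: 1 3,4,5-trimethoxybenzaldehyde; 2 (E)-crotylboronic acid pinacol ester
Product: 4 (1S,2S)-2-methyl-1-(3,4,5-trimethoxyphenyl)but-3-en-1-ol, via pinacol borate ester 3 (not isolated)
Conditions: (S)-TRIP phosphoric acid [(S)-3,3′-bis(2,4,6-triisopropylphenyl)-1,1′-binaphthyl-2,2′-diyl hydrogen phosphate] (5 mol %), 4 Å MS, PhMe, −30 °C; then aq. NaHCO3
Reagents that add atoms: none
Why: Chiral phosphoric acid-catalysed crotylboration of an aldehyde, in which the acid activates the pinacol boronate in a closed chair transition state, so the (E)-crotyl geometry becomes the anti relationship and the catalyst pocket selects the Si face of the aldehyde, setting C1 and C2 as S,S in one event.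

Step 2
Reactants: 4 (1S,2S)-2-methyl-1-(3,4,5-trimethoxyphenyl)but-3-en-1-ol
Product: 6 (1S,2S)-2-methyl-1-(3,4,5-trimethoxyphenyl)butane-1,4-diol, via alkylborane 5 (not isolated)
Conditions: 9-BBN (9-borabicyclo[3.3.1]nonane, 2.5 equiv; the excess allows for reaction at the free hydroxyl), THF, 0 → 25 °C; then 3 M NaOH, 30 % H2O2, 0 → 25 °C
Reagents that add atoms: hydrogen peroxide, OO
Why: Hydroboration–oxidation, in which the bulky dialkylborane places boron on the terminal carbon of the monosubstituted alkene and the C–B bond is oxidised with retention, so only the terminal carbon is functionalised and neither stereocentre is touched.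

Step 3
Reactants: 6 (1S,2S)-2-methyl-1-(3,4,5-trimethoxyphenyl)butane-1,4-diol
Product: 9 (4S,5S)-4-methyl-5-(3,4,5-trimethoxyphenyl)oxolan-2-one, via hydroxy aldehyde 7 (not isolated), via lactol 8 (not isolated)
Conditions: TEMPO [(2,2,6,6-tetramethylpiperidin-1-yl)oxyl] (0.2 equiv), PhI(OAc)2 (2.5 equiv), CH2Cl2, 25 °C
Reagents that add atoms: none
Why: Oxoammonium (TEMPO) oxidation with PhI(OAc)2 as terminal oxidant is faster at the primary than at the secondary alcohol; the hydroxy aldehyde closes to the five-membered lactol, which ties up the benzylic hydroxyl and is oxidised on to the lactone, so both stereocentres are carried over unchanged.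

Step 4
Reactants: 9 (4S,5S)-4-methyl-5-(3,4,5-trimethoxyphenyl)oxolan-2-one; 10 allyl bromide
Product: 12 (3S,4S,5S)-3-allyl-4-methyl-5-(3,4,5-trimethoxyphenyl)oxolan-2-one, via lithium lactone enolate 11 (not isolated)
Conditions: LiN(iPr)2 (1.05 equiv), THF, −78 °C; then 10 (1.2 equiv), −78 → −30 °C; aq. NH4Cl
Reagents that add atoms: none
Why: Alkylation of a lactone lithium enolate with a reactive allylic halide, in which the electrophile should enter anti to the adjacent C4 methyl group to give the 3,4-trans isomer; this centre is made planar again in step 6, so the 3,4-cis isomer would serve equally, and it is the order (allyl first, Michael acceptor second) that later places allyl cis to the methyl group.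

Step 5
Reactants: 13 3,3-dimethoxybutan-2-one
Product: 14 3-methoxybut-3-en-2-one
Conditions: p-TsOH·H2O (1 mol %), hydroquinone (trace), neat, 130–150 °C, MeOH distilled off; then distillation at reduced pressure, stored cold
Reagents that add atoms: none
Why: Acid-catalysed loss of methanol from a dimethyl ketal to the enol ether (the reaction type by which 2-methoxypropene is made from 2,2-dimethoxypropane), driven by removal of methanol, with the inhibitor suppressing polymerisation of the enone.

Step 6
Reactants: 12 (3S,4S,5S)-3-allyl-4-methyl-5-(3,4,5-trimethoxyphenyl)oxolan-2-one; 14 3-methoxybut-3-en-2-one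
Product: 18 (2S,3S,3aS,5RS)-3a-allyl-5-methoxy-3-methyl-2-(3,4,5-trimethoxyphenyl)-3,3a,4,5-tetrahydro-1-benzofuran-6(2H)-one (C5 epimers), via potassium lactone enolate 15 (not isolated), via Michael adduct enolate 16 (not isolated), via hydroxy diketone 17 (not isolated)
Conditions: KN(SiMe3)2 (1.05 equiv), THF, −78 °C; 14 (1.2 equiv, added slowly), −78 °C; t-BuOH (0.5 equiv), −78 → 25 °C; then 1 M HCl; then p-TsOH·H2O (5 mol %), MgSO4, CH2Cl2, 25 °C
Reagents that add atoms: none
Why: The fully formed enolate 15 adds to the unhindered methylene terminus of 14 (bond C3a–C4), the amine and tert-butanol relay a proton so that the methoxy-substituted enolate 16 equilibrates with its methyl ketone enolate, and that carbon attacks the lactone carbonyl (bond C7–C7a), after which the tetrahedral alkoxide collapses to the potassium 1,3-diketonate, a sink that pulls the reversible steps forward. The closest known reaction type is the Michael–Claisen (dimedone-type) synthesis of cyclohexane-1,3-diones from ester enolates and vinyl ketones, here with a lactone as the ester partner. The six-membered ring closes by a 6-exo-trig (6-enolexo) acylation, and on acidification the freed C2 hydroxyl of 17 adds 5-exo-trig to the C7a carbonyl and loses water toward C7 to give the vinylogous ester, attack at C6 being excluded because it would need a bridged seven-membered ring. The quaternary centre C3a is controlled by the neighbouring C3 methyl group of the lactone enolate, which shields one face so that the acceptor bonds anti to it and the allyl group ends cis to the methyl; C2 and C3 are untouched because the C2–O bond is never broken, and C5 forms as a mixture that disappears in step 8. The step needs conjugate C-alkylation without proton transfer from the more acidic methyl ketone of 14 to the tertiary lactone enolate, which is secured by preforming the enolate with a stoichiometric amide base at −78 °C and adding 14 slowly, a tetrasubstituted potassium enolate favouring 1,4- over carbonyl addition.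

Step 7
Reactants: 18 (2S,3S,3aS,5RS)-3a-allyl-5-methoxy-3-methyl-2-(3,4,5-trimethoxyphenyl)-3,3a,4,5-tetrahydro-1-benzofuran-6(2H)-one
Product: 20 (2S,3S,3aS)-3a-allyl-5-methoxy-3-methyl-6-(trimethylsilyloxy)-2-(3,4,5-trimethoxyphenyl)-2,3,3a,4-tetrahydro-1-benzofuran, via lithium dienolate 19 (not isolated)
Conditions: LiN(iPr)2 (1.3 equiv), THF, −78 °C; Me3SiCl (1.5 equiv), Et3N, −78 → 0 °C; pentane, filtration, concentration (no aqueous work-up), used directly
Reagents that add atoms: chlorotrimethylsilane, C[Si](C)(C)Cl
Why: Kinetic α′-deprotonation of a vinylogous ester (as in Stork–Danheiser chemistry) followed by O-silylation; C5 carries the only enolisable hydrogen (C7 is vinylic, C3a quaternary), so the C5=C6 silyl enol ether forms regiospecifically and both C5 epimers converge on it.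

Step 8
Reactants: 20 (2S,3S,3aS)-3a-allyl-5-methoxy-3-methyl-6-(trimethylsilyloxy)-2-(3,4,5-trimethoxyphenyl)-2,3,3a,4-tetrahydro-1-benzofuran
Product: 21 (2S,3S,3aR)-3a-allyl-5-methoxy-3-methyl-2-(3,4,5-trimethoxyphenyl)-3,3a-dihydro-1-benzofuran-6(2H)-one (CNP0197140.2)
Conditions: Pd(OAc)2 (1.1 equiv), MeCN, 25 °C; neutral work-up below 30 °C
Reagents that add atoms: none
Why: Saegusa–Ito oxidation, in which the silyl enol ether gives a palladium enolate bound at C5 and β-hydride elimination can only take a C4 hydrogen, forming the C4=C5 enone; the quaternary C3a prevents aromatisation and no stereocentre is involved (the descriptor at C3a changes from S to R only through the priority rules).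

**Compound list**
1 | 3,4,5-trimethoxybenzaldehyde | COc1cc(C=O)cc(OC)c1OC | starting material
2 | (E)-crotylboronic acid pinacol ester | C/C=C/CB1OC(C)(C)C(C)(C)O1 | starting material
3 | 4,4,5,5-tetramethyl-2-{[(1S,2S)-2-methyl-1-(3,4,5-trimethoxyphenyl)but-3-en-1-yl]oxy}-1,3,2-dioxaborolane (not isolated) | C=C[C@H](C)[C@H](OB1OC(C)(C)C(C)(C)O1)c1cc(OC)c(OC)c(OC)c1 | intermediate
4 | (1S,2S)-2-methyl-1-(3,4,5-trimethoxyphenyl)but-3-en-1-ol | C=C[C@H](C)[C@H](O)c1cc(OC)c(OC)c(OC)c1 | intermediate
5 | 9-[(3S,4S)-4-hydroxy-3-methyl-4-(3,4,5-trimethoxyphenyl)butyl]-9-borabicyclo[3.3.1]nonane (not isolated) | C[C@@H](CCB1C2CCCC1CCC2)[C@H](O)c1cc(OC)c(OC)c(OC)c1 | intermediate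
6 | (1S,2S)-2-methyl-1-(3,4,5-trimethoxyphenyl)butane-1,4-diol | OCC[C@H](C)[C@H](O)c1cc(OC)c(OC)c(OC)c1 | intermediate
7 | (3S,4S)-4-hydroxy-3-methyl-4-(3,4,5-trimethoxyphenyl)butanal (not isolated) | O=CC[C@H](C)[C@H](O)c1cc(OC)c(OC)c(OC)c1 | intermediate
8 | (4S,5S)-4-methyl-5-(3,4,5-trimethoxyphenyl)oxolan-2-ol, anomer mixture (not isolated) | OC1C[C@H](C)[C@@H](c2cc(OC)c(OC)c(OC)c2)O1 | intermediate
9 | (4S,5S)-4-methyl-5-(3,4,5-trimethoxyphenyl)oxolan-2-one (trans) | O=C1C[C@H](C)[C@@H](c2cc(OC)c(OC)c(OC)c2)O1 | intermediate
10 | allyl bromide | C=CCBr | starting material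
11 | lithium enolate of 9 (not isolated) | [Li+].[O-]C1=C[C@H](C)[C@@H](c2cc(OC)c(OC)c(OC)c2)O1 | intermediate
12 | (3S,4S,5S)-3-allyl-4-methyl-5-(3,4,5-trimethoxyphenyl)oxolan-2-one (trans,trans) | C=CC[C@@H]1C(=O)O[C@H](c2cc(OC)c(OC)c(OC)c2)[C@H]1C | intermediate
13 | 3,3-dimethoxybutan-2-one | COC(C)(OC)C(C)=O | starting material
14 | 3-methoxybut-3-en-2-one | COC(=C)C(C)=O | intermediate
15 | potassium enolate of 12 (not isolated) | [K+].[O-]C1=C(CC=C)[C@H](C)[C@@H](c2cc(OC)c(OC)c(OC)c2)O1 | intermediate
16 | potassium enolate of (3S,4S,5S)-3-allyl-3-(2-methoxy-3-oxobutyl)-4-methyl-5-(3,4,5-trimethoxyphenyl)oxolan-2-one, allyl cis to the C4 methyl (not isolated) | [K+].C=CC[C@@]1(CC(OC)=C(C)[O-])C(=O)O[C@H](c2cc(OC)c(OC)c(OC)c2)[C@H]1C | intermediate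
17 | (6S)-6-allyl-6-[(1S,2S)-1-hydroxy-1-(3,4,5-trimethoxyphenyl)propan-2-yl]-4-methoxycyclohexane-1,3-dione, C4 epimers (not isolated) | C=CC[C@]1(CC(OC)C(=O)CC1=O)[C@H](C)[C@H](O)c1cc(OC)c(OC)c(OC)c1 | intermediate
18 | (2S,3S,3aS,5RS)-3a-allyl-5-methoxy-3-methyl-2-(3,4,5-trimethoxyphenyl)-3,3a,4,5-tetrahydro-1-benzofuran-6(2H)-one | C=CC[C@@]12CC(OC)C(=O)C=C1O[C@H](c1cc(OC)c(OC)c(OC)c1)[C@H]2C | intermediate
19 | lithium dienolate of 18 (not isolated) | [Li+].C=CC[C@@]12CC(OC)=C([O-])C=C1O[C@H](c1cc(OC)c(OC)c(OC)c1)[C@H]2C | intermediate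
20 | (2S,3S,3aS)-3a-allyl-5-methoxy-3-methyl-6-(trimethylsilyloxy)-2-(3,4,5-trimethoxyphenyl)-2,3,3a,4-tetrahydro-1-benzofuran | C=CC[C@@]12CC(OC)=C(O[Si](C)(C)C)C=C1O[C@H](c1cc(OC)c(OC)c(OC)c1)[C@H]2C | intermediate
21 | (2S,3S,3aR)-3a-allyl-5-methoxy-3-methyl-2-(3,4,5-trimethoxyphenyl)-3,3a-dihydro-1-benzofuran-6(2H)-one | C=CC[C@@]12C=C(OC)C(=O)C=C1O[C@H](c1cc(OC)c(OC)c(OC)c1)[C@H]2C | target

**Step count**
Total: 8 steps. Longest linear sequence: 7 steps (steps 1, 2, 3, 4, 6, 7, 8) from 3,4,5-trimethoxybenzaldehyde; step 5 is a one-step side branch.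

**Steps most likely to fail, with fallbacks**

Step 6. Three processes may defeat it: proton transfer from the methyl ketone of the acceptor to the lactone enolate, followed by anionic oligomerisation of the enone; reversal of the Michael addition on warming before the Claisen closure; and bond formation on the aryl-bearing face being less selective than expected. The fallback separates the two bond formations. It sets out from 12: the potassium enolate 15 is trapped with Me3SiCl (THF, −78 °C) as the silyl ketene acetal F1. A Mukaiyama–Michael addition of F1 to 14 (Me3SiOTf, 10 mol %, CH2Cl2, −78 °C) should give the silyl enol ether adduct F2 under non-basic conditions, again by attack anti to the C4 methyl group. Work-up with 1 M HCl should free the keto lactone F3, which can be purified. Kinetic deprotonation of its methyl ketone (LiN(iPr)2, 1.2 equiv, THF, −78 °C) gives the lithium methyl enolate F4, which on warming to 0 °C should close onto the lactone carbonyl; acidification and the p-TsOH·H2O treatment of step 6 then pass through 17 and rejoin the route at 18.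

Step 8. Palladium may coordinate the terminal allyl alkene and cause double-bond migration, β-hydride elimination may be slow at the fully substituted, methoxy-bearing palladium enolate, and the silyl group may be lost hydrolytically with return to the ketone. The fallback is a selenoxide elimination and sets out from 18, bypassing 20. The enolate 19 (LiN(iPr)2, THF, −78 °C) is quenched with PhSeCl to give the α-phenylselanyl ketone F5. Oxidation (30 % H2O2, pyridine, CH2Cl2, 0 °C) gives the selenoxide F6, whose syn-elimination can only take a C4 hydrogen, so the route is rejoined at 21.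

Step 1. Face selectivity in the catalytic crotyl transfer to the electron-rich aldehyde may be insufficient or inverted, which would erode the enantiomeric purity that every later compound inherits. The fallback replaces allylboration by iridium-catalysed transfer-hydrogenative crotylation and sets out from 1: but-3-en-2-yl acetate, [Ir(cod)Cl]2 (2.5 mol %), SEGPHOS (5 mol %, antipode chosen for the 1S,2S product), 4-cyano-3-nitrobenzoic acid (10 mol %), Cs2CO3 (20 mol %), propan-2-ol (2 equiv), THF, 90 °C. This anti-selective coupling should give the homoallylic alcohol directly and rejoins the route at 4.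

Further compounds
F1 | step 6 | {[(4S,5S)-3-allyl-4-methyl-5-(3,4,5-trimethoxyphenyl)-4,5-dihydrofuran-2-yl]oxy}trimethylsilane | C=CCC1=C(O[Si](C)(C)C)O[C@H](c2cc(OC)c(OC)c(OC)c2)[C@H]1C
F2 | step 6 | (3S,4S,5S)-3-allyl-3-[2-methoxy-3-(trimethylsilyloxy)but-2-en-1-yl]-4-methyl-5-(3,4,5-trimethoxyphenyl)oxolan-2-one | C=CC[C@@]1(CC(OC)=C(C)O[Si](C)(C)C)C(=O)O[C@H](c2cc(OC)c(OC)c(OC)c2)[C@H]1C
F3 | step 6 | (3S,4S,5S)-3-allyl-3-(2-methoxy-3-oxobutyl)-4-methyl-5-(3,4,5-trimethoxyphenyl)oxolan-2-one (side-chain epimers) | C=CC[C@@]1(CC(OC)C(C)=O)C(=O)O[C@H](c2cc(OC)c(OC)c(OC)c2)[C@H]1C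
F4 | step 6 | lithium methyl enolate of F3 | [Li+].C=CC[C@@]1(CC(OC)C(=C)[O-])C(=O)O[C@H](c2cc(OC)c(OC)c(OC)c2)[C@H]1C
F5 | step 8 | (2S,3S,3aS)-3a-allyl-5-methoxy-3-methyl-5-(phenylselanyl)-2-(3,4,5-trimethoxyphenyl)-3,3a,4,5-tetrahydro-1-benzofuran-6(2H)-one (C5 epimers) | C=CC[C@@]12CC(OC)([Se]c3ccccc3)C(=O)C=C1O[C@H](c1cc(OC)c(OC)c(OC)c1)[C@H]2C
F6 | step 8 | selenoxide of F5 | C=CC[C@@]12CC(OC)([Se](=O)c3ccccc3)C(=O)C=C1O[C@H](c1cc(OC)c(OC)c(OC)c1)[C@H]2C
F0 | step 1 | none | none
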